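Ring labels: A is the benzo ring of the chroman, B the 4-hydroxyphenyl group at C2, C the pyran ring, D the acylphloroglucinol at C4. The retrosynthesis cuts the five phenol protecting groups, then C2–C3 and C4–C4a together, then the vinyl, formyl and acyl C–C bonds on ring D and the two acetal C–O bonds at C2.
Enabling feature: in C4a=C8a–O1–C2, an aryl ether oxygen of ring A adjoins a benzylic carbon bearing ring B. This is a latent O-aryl oxocarbenium ion (a cationic 2-oxadiene). C3–C4 is a two-carbon unit whose C4 is attached to the electron-rich ring D, that is, the vinyl group of a styrene.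
Forward: phloroglucinol is acylated, formylated, benzylated and methylenated to the ring D styrene. In parallel, 4-benzyloxybenzaldehyde goes through its gem-dichloride to the symmetrical bis(3-benzyloxyphenyl) acetal, which carries rings A and B.
Acetal and styrene are joined in a cationic formal [4+2] cycloaddition that closes ring C, the only ring built. Hydrogenolysis of five benzyl ethers ends the route.
Stereochemistry: C2 (S) comes from the chiral counter-anion of an imidodiphosphorimidate (IDPi) acid in the first C–C bond formation. C4 (S) is relayed from C2 by a diequatorial, 2,4-cis chair-like closure.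
Key step: step 7

Assumption: which antipode of the IDPi acid delivers (2S) has to be found by experiment; the route is written for that antipode, and both are accessible from (R)- or (S)-BINOL.

Step 1
Reactants: 1 phloroglucinol (benzene-1,3,5-triol); 2 9-phenylnonanoic acid
Product: 3 1-(2,4,6-trihydroxyphenyl)-9-phenylnonan-1-one
Conditions: BF3·OEt2 (as solvent), 85 °C; aq. NaOAc work-up
Reagents that add atoms: none
Why: Friedel–Crafts acylation with the free acid in BF3·OEt2 should work because phloroglucinol is by far the most nucleophilic arene present (the terminal phenyl ring does not compete) and the chelated ketone formed resists a second acylation.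

Step 2
Reactants: 3 1-(2,4,6-trihydroxyphenyl)-9-phenylnonan-1-one
Product: 5 2,4,6-trihydroxy-3-(9-phenylnonanoyl)benzaldehyde, via aryl iminium chloride 4 (not isolated)
Conditions: POCl3 (1.1 equiv), DMF (1.2 equiv), EtOAc, 0 °C → rt; then H2O, rt
Reagents that add atoms: N,N-dimethylformamide, CN(C)C=O; water, O
Why: In this Vilsmeier–Haack formylation the two free ring carbons of 3 are equivalent and far more nucleophilic than the enol of the chelated ketone, so one equivalent of chloroiminium salt at or below room temperature should formylate the ring once rather than build a chromone, and the new formyl group deactivates the ring towards a second attack.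

Step 3
Reactants: 5 2,4,6-trihydroxy-3-(9-phenylnonanoyl)benzaldehyde
Product: 6 2,4,6-tris(benzyloxy)-3-(9-phenylnonanoyl)benzaldehyde
Conditions: BnBr (4 equiv), K2CO3 (5 equiv), DMF, 60 °C
Reagents that add atoms: benzyl bromide, BrCc1ccccc1
Why: In this Williamson etherification in a polar aprotic solvent the potassium phenoxides should react at oxygen, the two carbonyl groups lower the nucleophilicity of the one remaining ring carbon, and warming overcomes the chelation of the hydroxyl groups.

Step 4
Reactants: 6 2,4,6-tris(benzyloxy)-3-(9-phenylnonanoyl)benzaldehyde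
Product: 7 1-[2,4,6-tris(benzyloxy)-3-vinylphenyl]-9-phenylnonan-1-one
Conditions: MePPh3Br (1.1 equiv), KOt-Bu (1.05 equiv), THF, 0 °C; then 6, −20 °C → rt
Reagents that add atoms: methyltriphenylphosphonium bromide, C[P+](c1ccccc1)(c1ccccc1)c1ccccc1.[Br-]
Why: In this Wittig methylenation the aldehyde reacts much faster with the unstabilised ylide than the aryl alkyl ketone, which is shielded by two ortho benzyloxy groups and at worst is enolised reversibly, so about one equivalent of ylide should be chemoselective.

Step 5
Reactants: 8 4-benzyloxybenzaldehyde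
Product: 9 1-(benzyloxy)-4-(dichloromethyl)benzene
Conditions: SOCl2 (3 equiv), DMF (cat.), CH2Cl2, rt → 40 °C; volatiles removed, used crude at once
Reagents that add atoms: thionyl chloride, O=S(Cl)Cl
Why: In this DMF-catalysed deoxygenative gem-dichlorination of an aromatic aldehyde with SOCl2 the para-alkoxy group assists both C–O ionisations and the aryl benzyl ether is inert to the reagent.

Step 6
Reactants: 9 1-(benzyloxy)-4-(dichloromethyl)benzene; 10 3-benzyloxyphenol (2.2 equiv)
Product: 11 4-benzyloxybenzaldehyde bis(3-benzyloxyphenyl) acetal (1-(benzyloxy)-4-{bis[3-(benzyloxy)phenoxy]methyl}benzene, achiral)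
Conditions: Cs2CO3 (3 equiv), DMF, 0 °C → rt; chromatography on Et3N-washed silica
Reagents that add atoms: none
Why: This double Williamson-type (SN1-like) substitution of a benzal chloride by a phenoxide is the classical entry to diaryl acetals, the basic medium avoids acid-induced Friedel–Crafts attack on the electron-rich phenol, and the polar aprotic solvent with the large caesium counter-ion favours O- over C-alkylation.

Step 7
Reactants: 11 4-benzyloxybenzaldehyde bis(3-benzyloxyphenyl) acetal (1.5 equiv); 7 1-[2,4,6-tris(benzyloxy)-3-vinylphenyl]-9-phenylnonan-1-one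
Product: 14 1-{2,4,6-tris(benzyloxy)-3-[(2S,4S)-7-(benzyloxy)-2-[4-(benzyloxy)phenyl]chroman-4-yl]phenyl}-9-phenylnonan-1-one (pentabenzyl ether of the target), via aryloxycarbenium ion 12 (not isolated), via C4 benzylic cation 13 (not isolated)
Conditions: BINOL-derived IDPi Brønsted acid (3,3'-aryl, N-triflyl; 5 mol %), 4 Å MS, toluene/CH2Cl2, −60 °C, 7 added by syringe pump over 12 h; Et3N quench
Reagents that add atoms: none
Why: Proposed new method: the strong, confined IDPi acid protonates one of the two identical aryloxy groups of 11, so that loss of 3-benzyloxyphenol can lead only to the aryloxycarbenium ion 12 (a methyl aryl acetal could also ionise the wrong way, by loss of the phenol), the CH2 terminus of 7 then bonds to C2 to give cation 13, whose charge at C4 is carried by the two ortho and the one para benzyloxy group of ring D, and ring A captures C4 with loss of a proton that regenerates the acid. The closest known reaction types are the SnCl4-promoted oxa-Povarov reaction of O-aryl mixed acetals with styrenes, which gives racemic 2,4-cis chromans, and IDPi-catalysed enantioselective Prins-type additions of styrenes to oxocarbenium ions; the new element is the pairing of an acyclic aryloxycarbenium ion with a chiral anion. Ring C closes by intramolecular Friedel–Crafts alkylation, a six-membered cation–arene closure in which the attacking C4a=C8a bond of ring A lies inside the new ring (endo mode), so that overall the step is a stepwise formal [4+2] cycloaddition forming C2–C3 and C4–C4a. C2 is set under catalyst control when the anion shields one face of planar 12 during the first bond formation, and C4 is set under substrate control because the chair-like closure places ring B and ring D both equatorial, which is the 2,4-cis relation and, with (2S), means (4S). The step needs site selectivity on ring A, secured by the benzyloxy group para to the attacked carbon and by crowding at the alternative carbon between the two oxygens, and chemoselectivity for the vinyl group over the free C5–H of ring D, secured by the open CH2 terminus as against a ring carbon flanked by two benzyloxy groups. Feeding 7 slowly into an excess of 11 at low temperature keeps its protonation and cationic oligomerisation in check and protects 14 from acid-induced reopening at C2–O1.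

Step 8
Reactants: 14 pentabenzyl ether of the target, (2S,4S)
Product: 15 1-{2,4,6-trihydroxy-3-[(2S,4S)-7-hydroxy-2-(4-hydroxyphenyl)chroman-4-yl]phenyl}-9-phenylnonan-1-one (target)
Conditions: H2 (1 atm), 10 % Pd/C, EtOAc/EtOH, rt
Reagents that add atoms: none
Why: In this catalytic hydrogenolysis of aryl benzyl ethers the five primary O–CH2Ph bonds should be cleaved much faster than the secondary, ring-bound C2–O1 bond, the hindered and then chelated ketone and the arenes are untouched at 1 atm, and the neutral medium avoids ionisation at C2 or C4, so both stereocentres are kept.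

Compound list
1 | phloroglucinol | Oc1cc(O)cc(O)c1 | starting material
2 | 9-phenylnonanoic acid | O=C(O)CCCCCCCCc1ccccc1 | starting material
3 | 1-(2,4,6-trihydroxyphenyl)-9-phenylnonan-1-one | O=C(CCCCCCCCc1ccccc1)c1c(O)cc(O)cc1O | intermediate
4 | N,N-dimethyl-[2,4,6-trihydroxy-3-(9-phenylnonanoyl)benzylidene]iminium chloride (not isolated) | C[N+](C)=Cc1c(O)cc(O)c(C(=O)CCCCCCCCc2ccccc2)c1O.[Cl-] | intermediate
5 | 2,4,6-trihydroxy-3-(9-phenylnonanoyl)benzaldehyde | O=Cc1c(O)cc(O)c(C(=O)CCCCCCCCc2ccccc2)c1O | intermediate
6 | 2,4,6-tris(benzyloxy)-3-(9-phenylnonanoyl)benzaldehyde | O=Cc1c(OCc2ccccc2)cc(OCc2ccccc2)c(C(=O)CCCCCCCCc2ccccc2)c1OCc1ccccc1 | intermediate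
7 | 1-[2,4,6-tris(benzyloxy)-3-vinylphenyl]-9-phenylnonan-1-one | C=Cc1c(OCc2ccccc2)cc(OCc2ccccc2)c(C(=O)CCCCCCCCc2ccccc2)c1OCc1ccccc1 | intermediate
8 | 4-benzyloxybenzaldehyde | O=Cc1ccc(OCc2ccccc2)cc1 | starting material
9 | 1-(benzyloxy)-4-(dichloromethyl)benzene | ClC(Cl)c1ccc(OCc2ccccc2)cc1 | intermediate
10 | 3-benzyloxyphenol | Oc1cccc(OCc2ccccc2)c1 | starting material
11 | 4-benzyloxybenzaldehyde bis(3-benzyloxyphenyl) acetal | C(Oc1cccc(OCc2ccccc2)c1)(Oc1cccc(OCc2ccccc2)c1)c1ccc(OCc2ccccc2)cc1 | intermediate
12 | [4-(benzyloxy)benzylidene][3-(benzyloxy)phenyl]oxonium ion, counter-ion the IDPi anion (not isolated) | C(=[O+]c1cccc(OCc2ccccc2)c1)c1ccc(OCc2ccccc2)cc1 | intermediate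
13 | (3S)-3-[3-(benzyloxy)phenoxy]-3-[4-(benzyloxy)phenyl]-1-[2,4,6-tris(benzyloxy)-3-(9-phenylnonanoyl)phenyl]propan-1-ylium, counter-ion the IDPi anion (not isolated) | O=C(CCCCCCCCc1ccccc1)c1c(OCc2ccccc2)cc(OCc2ccccc2)c([CH+]C[C@@H](c2ccc(OCc3ccccc3)cc2)Oc2cccc(OCc3ccccc3)c2)c1OCc1ccccc1 | intermediate
14 | 1-{2,4,6-tris(benzyloxy)-3-[(2S,4S)-7-(benzyloxy)-2-[4-(benzyloxy)phenyl]chroman-4-yl]phenyl}-9-phenylnonan-1-one | O=C(CCCCCCCCc1ccccc1)c1c(OCc2ccccc2)cc(OCc2ccccc2)c([C@H]2C[C@@H](c3ccc(OCc4ccccc4)cc3)Oc3cc(OCc4ccccc4)ccc32)c1OCc1ccccc1 | intermediate
15 | 1-{2,4,6-trihydroxy-3-[(2S,4S)-7-hydroxy-2-(4-hydroxyphenyl)chroman-4-yl]phenyl}-9-phenylnonan-1-one | O=C(CCCCCCCCc1ccccc1)c1c(O)cc(O)c([C@H]2C[C@@H](c3ccc(O)cc3)Oc3cc(O)ccc32)c1O | target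

Total step count: 8. Longest linear sequence: 6 (steps 1, 2, 3, 4, 7, 8).

Steps most likely to fail

**Step 7.** The risks are:
- poor facial discrimination within the ion pair;
- Friedel–Crafts capture of the oxocarbenium ion by the liberated phenol or by the free C5–H position of ring D;
- acid-induced oligomerisation of the styrene.

**Step 6.** The risks are C-alkylation of the ambident phenoxide by the easily ionised dichloride, and hydrolysis of dichloride or acetal on handling. In the fallback the aryloxy group is introduced once only, through an α-chloro ether. It sets out from 8 and 10 and comes back to the route at 14. HC(OMe)3 with catalytic TsOH in MeOH converts 8 into the dimethyl acetal F1. Acetyl chloride with catalytic ZnCl2 exchanges one methoxy group for chloride to give the α-chlorobenzyl methyl ether F2. F2 is not isolated but treated with 10 and Cs2CO3 in DMF to give the methyl 3-benzyloxyphenyl mixed acetal F3. F3 takes the place of 11 in step 7, with 5 Å MS to bind the methanol, and the route is rejoined at 14. F3 belongs to the acetal class on which the SnCl4-promoted reaction is established. Its drawback under a Brønsted acid, the competing departure of the phenol, is the reason it is held in reserve.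

**Step 3.** The risks are incomplete etherification of the chelated hydroxyl groups, and C-benzylation with loss of aromaticity. In the fallback the benzyl ethers are in place before either carbonyl group is introduced. It sets out from 2 and comes back to the route at 6, so steps 1 to 3 are bypassed. Trifluoroacetic anhydride in CH2Cl2 at 0 °C turns 2 into the mixed 9-phenylnonanoic trifluoroacetic anhydride F5. This acylates commercial 1,3,5-tris(benzyloxy)benzene F4 (Friedel–Crafts acylation without a metal halide, so that the ortho benzyl ethers are not cleaved) to 1-[2,4,6-tris(benzyloxy)phenyl]-9-phenylnonan-1-one F6. Vilsmeier–Haack formylation (POCl3, DMF, 40 °C) at one of the two equivalent free ring carbons proceeds through the tribenzyl iminium chloride F7. Hydrolysis with aq. NaOAc gives 6. With no free ortho hydroxyl group, chromone formation is excluded as well.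

Further compounds
F1 | step 6 | 1-(benzyloxy)-4-(dimethoxymethyl)benzene | COC(OC)c1ccc(OCc2ccccc2)cc1
F2 | step 6 | racemic 1-(benzyloxy)-4-[chloro(methoxy)methyl]benzene | COC(Cl)c1ccc(OCc2ccccc2)cc1
F3 | step 6 | racemic 1-(benzyloxy)-3-{[4-(benzyloxy)phenyl](methoxy)methoxy}benzene | COC(Oc1cccc(OCc2ccccc2)c1)c1ccc(OCc2ccccc2)cc1
F4 | step 3 | 1,3,5-tris(benzyloxy)benzene | c1c(OCc2ccccc2)cc(OCc2ccccc2)cc1OCc1ccccc1
F5 | step 3 | 9-phenylnonanoic trifluoroacetic anhydride | O=C(CCCCCCCCc1ccccc1)OC(=O)C(F)(F)F
F6 | step 3 | 1-[2,4,6-tris(benzyloxy)phenyl]-9-phenylnonan-1-one | O=C(CCCCCCCCc1ccccc1)c1c(OCc2ccccc2)cc(OCc2ccccc2)cc1OCc1ccccc1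
F7 | step 3 | N,N-dimethyl-[2,4,6-tris(benzyloxy)-3-(9-phenylnonanoyl)benzylidene]iminium chloride | C[N+](C)=Cc1c(OCc2ccccc2)cc(OCc2ccccc2)c(C(=O)CCCCCCCCc2ccccc2)c1OCc1ccccc1.[Cl-]
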